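## Structural features

The target is a (3R)-isoflavan: a 3,4-dihydro-2H-chromene (benzene ring A fused to the dihydropyran ring C) that carries a second benzene ring (ring B) through C1′ on C3. Ring A has three differentiated oxygens (the ring oxygen O1 on C8a, OMe on C5, free OH on C7). Ring B is 1′,2′,3′,4′-tetrasubstituted, with OH on C2′, a 3-methylbut-2-enyl (prenyl) group on C3′ and OMe on C4′. C3 is the only stereocentre: a tertiary benzylic C–H between the methylene groups C2 and C4, with no neighbouring stereocentre, heteroatom or carbonyl group to relay chirality from. The fragile parts are the prenyl alkene, which rules out hydrogenation, hydrogenolysis and strong acid (cyclisation onto the ortho 2′-OH to a 2,2-dimethylchroman), and the two electron-rich phenols, which oxidise easily. The real difficulty is to set an isolated, purely carbon-substituted stereocentre in absolute terms without reductive methods, and to place the substituents on both rings with full regiocontrol. The key step uses the hydrogen on C3: with a hydroxymethyl group in its place, C3 is a quaternary prochiral carbon whose two CH2OH arms (the future C2 arm and the extra arm) are enantiotopic, so forming O1–C8a from one arm closes ring C and creates the stereocentre at once.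

## Logic of the disconnections

**20 back to 18 (through 19).** The O7–H bond is replaced by O–Si (19) and then the O2′–H bond by O–CH2OCH3 (18); no skeletal bond is cut. Both phenols must stay silent through base, hydride, copper and rhodium chemistry. The gain is that every earlier intermediate is a neutral aryl ether. The demand is two unmaskings mild enough for a prenyl group next to the 2′-OH, so the acetal goes under dilute acid and the silyl ether under buffered fluoride.

**18 back to 16 (through 17).** The C3–H bond is exchanged for C3–CHO (17) and then C3–CH2OH (16), adding one carbon in the backward sense. With the arm, C3 is quaternary, cannot epimerise, and has a twin of the C2 arm. The forward excision must go with retention (rhodium-mediated decarbonylation) and must not lose a β-hydrogen.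

**16 back to 15.** The O1–C8a bond is cut. This removes ring C and the stereocentre together: 15 is achiral, with a mirror plane through C3, C1′ and C4. The forward step must select one of two enantiotopic CH2OH groups, which calls for a chiral ligand on copper, and the aryl bromide must reach this point intact.

**15 back to 13 and 5 (through 14).** The two C–OH groups are taken back to esters (14), and the C3–C4 bond is then cut to the stabilised carbanion of 13 and the benzylic electrophile 5. A malonate supplies both arms in one reduction and builds the quaternary carbon by a single alkylation; this is also the point where the two aromatic halves meet. The demand is a hindered SN2 reaction between a tertiary enolate and a 2,6-disubstituted benzyl bromide, and a hydride reduction that spares the aryl bromide.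

**13 back to 11 and 12.** The C3–C1′ bond is cut, giving an aryl bromide and a malonate. This avoids any separate arylacetate synthesis. The forward step needs oxidative addition of palladium into an electron-rich, ortho-alkoxy aryl bromide in the presence of the prenyl alkene.

**11 back to 6 and 7 (through 10, 9, 8).** The acetal O–C bond is cut (10). The C3′–CH2 bond of the prenyl group is traced through a [3,3] shift to the O–C(CH3)2 bond of 9, which comes from the alkyne 8 and, by cutting the same O–C bond, from 6 and 7. Intramolecular delivery gives ortho-specific C-prenylation; the bromine blocks the other ortho position and later serves step 8. The demand is a semi-hydrogenation that stops at the alkene and leaves the aryl bromide alone.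

**5 back to 1 (through 4, 3, 2).** The C–Br bond goes back to C–OH (4) and C=O (3); the C4–C4a bond is then cut to an aryl anion between Br and OMe of 2 and a formyl equivalent, and 2 comes from 1 by an O–Si cut. That ring position is the most acidic C–H, and the bulky silyl ether shields the other two. The forward step needs low temperature (to avoid loss of LiBr to an aryne) and clean regioselective deprotonation.

## Other disconnections considered

**Alternative 1:** The cut is C3–C4, made after tying C4 to O2′ of ring B, so the isoflavan is reached through a pterocarpan.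
- Forward key step: the aryldiazoacetate A1 would be decomposed by Rh2(S-PTTL)4 (or its antipode), and the carbene would insert into the benzylic, oxygen-activated C–H of the O2′–CH2 ether to give the cis-dihydrobenzofuran A2, setting C3 and C4 together. Ester reduction, desilylation and etherification with the C8a phenol would give the pterocarpan A3, whose C4–O2′ bond would then be cleaved reductively.
- In favour: C3 is made directly in a C–C bond-forming event under catalyst control, no carbon is added and removed, and no stoichiometric rhodium is needed. On directness and atom economy this plan is better than the chosen one.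
- Against: a second stereocentre (C4) is built only to be erased. The insertion site is flanked by both ortho substituents of ring A. A2 has an acidic C3–H next to ester and aryl and could epimerise before reduction. Above all, the C4–O2′ cleavage of A3 cannot be a catalytic hydrogenolysis because of the prenyl alkene, and dissolving-metal or ionic reductions threaten the same alkene and the phenols.
- Comparison: both plans rest on one catalytic asymmetric step of a known class with comparable expected selectivity. The chosen plan keeps C3 non-epimerisable until its configuration is fixed, which A2 does not. Step count is about equal, since A1 needs the same ring-B prenylation plus etherification and diazo transfer, and four operations follow the insertion.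

**Alternative 2:** Ring A is cut along C4a–C8a, C5–C6 and C8–C8a.
- Forward key step: heating the cyclobutenone A4 would open it to a vinylketene, which would add to the enantiopure ynol ether A5; ring opening, six-electron ring closure and tautomerisation would give the phenol A6 with OH on C8a, the chain on C4a, OMe on C5 and O-allyl on C7.
- In favour: the three ring-A oxygens are differentiated by construction and placed by the mechanism. On ring-A regiocontrol this plan is better than the chosen one, which relies on a selective deprotonation. The key step needs no metal.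
- Against: the benzannulation leaves the stereocentre untouched, so C3 must be set in A5 by a separate asymmetric operation. A5 is a sensitive methyl ynol ether to be made on a functionalised chiral fragment, and A4 is not a shelf compound. The ketene cascade runs hot in the presence of the prenyl alkene and the acetal. After A6, ring C must still be closed and two different phenol protecting groups removed.
- Comparison: ring closure from A6 would be as dependable as the copper-mediated one, and the configurational stability of C3 is equal in both plans. The sequence is longer, because stereocentre, ynol ether and ring closure each cost separate steps, where the chosen plan makes ring C and C3 in one operation.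

**Alternative 3:** Ring B is cut along C1′–C2′, C2′–C3′ and C4′–C5′.
- Forward key step: irradiation of the diazoketone A7 would trigger a Wolff rearrangement to a vinylketene, which would combine with the ynol ether A8 by the same cascade to give the phenol A9, the same compound as 19.
- In favour: the crowded ring B, with prenyl, OMe and free 2′-OH, would arise in one regio-defined step. That avoids the propargylation, semi-hydrogenation and Claisen sequence, the acetal, and the acidic deprotection next to the prenyl group; on these points the alternative is better. The last step is equal (the same desilylation).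
- Against: C3 must already be present in A7, where it is allylic and γ to the ketone, so basic diazo-transfer conditions and the ketene stages could racemise it. Vinylketenes from acyclic enones are the less efficient class for this annulation. A8 is volatile and sensitive. Enantiopure A7 needs its own asymmetric chroman synthesis plus chain extension.
- Comparison: the key step would form three C–C bonds but no stereocentre, whereas the chosen plan spends its strategic step on the stereocentre. Overall step economy would be worse.

Key step: step 11

Assumption: the sense of enantiotopic-group selection by the copper–diamine catalyst cannot be predicted reliably for this substrate, so the ligand antipode that gives (R)-16 (both are commercial) is to be fixed in the first run by assigning the configuration of 16.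

## Steps

Step 1
Reactants: 1 3-bromo-5-methoxyphenol
Product: 2 (3-bromo-5-methoxyphenoxy)tri(propan-2-yl)silane
Conditions: TIPSCl, imidazole, DMF, rt
Reagents that add atoms: chlorotri(propan-2-yl)silane (TIPSCl), CC(C)[Si](Cl)(C(C)C)C(C)C
Why: Imidazole-promoted O-silylation of the phenol; the bulky TIPS ether masks O7 through the basic and hydride steps and, as a poor directing group, shields both of its ortho positions in step 2.

Step 2
Reactants: 2 (3-bromo-5-methoxyphenoxy)tri(propan-2-yl)silane
Product: 4 (2-bromo-6-methoxy-4-{[tri(propan-2-yl)silyl]oxy}phenyl)methanol, via the benzaldehyde 3 (not isolated)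
Conditions: LDA, THF, −78 °C; DMF, −78 to 0 °C; then MeOH, NaBH4, 0 °C
Reagents that add atoms: N,N-dimethylformamide, CN(C)C=O
Why: Directed ortho-metalation: LDA should remove the proton flanked by Br and OMe (acidified by both, OMe coordinates lithium, the positions next to OTIPS are blocked), and the aryllithium is kept cold to avoid loss of LiBr. Formylation with DMF gives 3, which NaBH4 reduces in the same flask.

Step 3
Reactants: 4 (2-bromo-6-methoxy-4-{[tri(propan-2-yl)silyl]oxy}phenyl)methanol
Product: 5 [3-bromo-4-(bromomethyl)-5-methoxyphenoxy]tri(propan-2-yl)silane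
Conditions: CBr4, PPh3, CH2Cl2, 0 °C; used at once
Reagents that add atoms: tetrabromomethane, BrC(Br)(Br)Br
Why: Appel bromination under neutral conditions, so the silyl ether is not exposed to HBr; the electron-rich benzyl bromide is taken on without storage.

Step 4
Reactants: 6 2-bromo-5-methoxyphenol; 7 3-chloro-3-methylbut-1-yne
Product: 8 1-bromo-4-methoxy-2-[(2-methylbut-3-yn-2-yl)oxy]benzene
Conditions: DBU, CuCl2·2H2O (cat.), MeCN, 0 °C to rt
Reagents that add atoms: none
Why: Copper-catalysed propargylic O-alkylation of the phenol by the tertiary propargyl chloride (substitution through a copper acetylide/allenylidene species), which gives the tertiary ether without elimination.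

Step 5
Reactants: 8 1-bromo-4-methoxy-2-[(2-methylbut-3-yn-2-yl)oxy]benzene
Product: 9 1-bromo-4-methoxy-2-[(2-methylbut-3-en-2-yl)oxy]benzene
Conditions: H2 (1 atm), Pd/CaCO3 poisoned with Pb(OAc)2 (Lindlar catalyst), quinoline, EtOAc, rt
Reagents that add atoms: none
Why: Lindlar semi-hydrogenation of the terminal alkyne to the alkene; the poisoned catalyst should leave the aryl bromide and the aryl ether alone.

Step 6
Reactants: 9 1-bromo-4-methoxy-2-[(2-methylbut-3-en-2-yl)oxy]benzene
Product: 10 6-bromo-3-methoxy-2-(3-methylbut-2-en-1-yl)phenol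
Conditions: PhNEt2, 150 °C
Reagents that add atoms: none
Why: Aromatic Claisen rearrangement ([3,3]-sigmatropic, with allyl inversion) turns the 1,1-dimethylallyl ether into the ortho-prenyl phenol; the only free ortho position is C6 (the other bears Br), and the amine solvent suppresses acid-catalysed cyclisation of the product.

Step 7
Reactants: 10 6-bromo-3-methoxy-2-(3-methylbut-2-en-1-yl)phenol
Product: 11 1-bromo-4-methoxy-2-(methoxymethoxy)-3-(3-methylbut-2-en-1-yl)benzene
Conditions: NaH, MOMCl, THF/DMF, 0 °C to rt
Reagents that add atoms: chloromethyl methyl ether (MOMCl), COCCl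
Why: Williamson-type O-alkylation of the hindered phenoxide; the MOM acetal is small next to the future quaternary carbon and stable to palladium catalysis, enolates, LiAlH4, Cs2CO3 and RhCl(PPh3)3.

Step 8
Reactants: 11 1-bromo-4-methoxy-2-(methoxymethoxy)-3-(3-methylbut-2-en-1-yl)benzene; 12 diethyl propanedioate (diethyl malonate)
Product: 13 diethyl 2-[4-methoxy-2-(methoxymethoxy)-3-(3-methylbut-2-en-1-yl)phenyl]propanedioate
Conditions: Pd(dba)2 (2 mol %), P(t-Bu)3·HBF4 (4 mol %), K3PO4, toluene, 80 °C
Reagents that add atoms: none
Why: Palladium-catalysed α-arylation of a malonate: oxidative addition of the aryl bromide to zerovalent palladium bearing the bulky electron-rich phosphine, exchange with the malonate enolate and C–C reductive elimination. The acidic product stays as its enolate, which prevents a second arylation.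

Step 9
Reactants: 13 diethyl 2-[4-methoxy-2-(methoxymethoxy)-3-(3-methylbut-2-en-1-yl)phenyl]propanedioate; 5 [3-bromo-4-(bromomethyl)-5-methoxyphenoxy]tri(propan-2-yl)silane
Product: 14 diethyl 2-[(2-bromo-6-methoxy-4-{[tri(propan-2-yl)silyl]oxy}phenyl)methyl]-2-[4-methoxy-2-(methoxymethoxy)-3-(3-methylbut-2-en-1-yl)phenyl]propanedioate
Conditions: NaH, THF/DMF (4:1), 0 °C; then 5, rt to 40 °C
Reagents that add atoms: none
Why: SN2 alkylation of the sodium arylmalonate enolate by the activated benzylic bromide forms the C3–C4 bond and the quaternary carbon; no stereocentre arises because the two ester groups are identical.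

Step 10
Reactants: 14 diethyl 2-[(2-bromo-6-methoxy-4-{[tri(propan-2-yl)silyl]oxy}phenyl)methyl]-2-[4-methoxy-2-(methoxymethoxy)-3-(3-methylbut-2-en-1-yl)phenyl]propanedioate
Product: 15 2-[(2-bromo-6-methoxy-4-{[tri(propan-2-yl)silyl]oxy}phenyl)methyl]-2-[4-methoxy-2-(methoxymethoxy)-3-(3-methylbut-2-en-1-yl)phenyl]propane-1,3-diol
Conditions: LiAlH4, THF, 0 °C to rt
Reagents that add atoms: none
Why: Hydride reduction of both esters gives the prochiral 2,2-disubstituted propane-1,3-diol in one operation; aryl bromide, silyl ether and acetal should tolerate LiAlH4 at this temperature.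

Step 11
Reactants: 15 2-[(2-bromo-6-methoxy-4-{[tri(propan-2-yl)silyl]oxy}phenyl)methyl]-2-[4-methoxy-2-(methoxymethoxy)-3-(3-methylbut-2-en-1-yl)phenyl]propane-1,3-diol
Product: 16 [(3R)-5-methoxy-3-[4-methoxy-2-(methoxymethoxy)-3-(3-methylbut-2-en-1-yl)phenyl]-7-{[tri(propan-2-yl)silyl]oxy}-3,4-dihydro-2H-chromen-3-yl]methanol
Conditions: CuI (10 mol %), (1S,2S)- or (1R,2R)-N,N′-dimethyl-1,2-diphenylethane-1,2-diamine (20 mol %, antipode as in the assumption), Cs2CO3, 4 Å MS, MeCN, 40–60 °C
Reagents that add atoms: none
Why: Cs2CO3 deprotonates one hydroxyl and a diamine-bound alkoxide of monovalent copper forms. Intramolecular oxidative addition of the C8a–Br bond then gives a trivalent copper aryl alkoxide in a seven-membered metallacycle (Cu, O, CH2, C3, C4, C4a, C8a), and C–O reductive elimination makes the O1–C8a bond. The closest known reaction type is the copper-catalysed (Ullmann-type) enantioselective desymmetrising intramolecular O-arylation of 2-(2-halobenzyl)propane-1,3-diols to chroman-3-ylmethanols. Ring C closes in a formal 6-exo mode: the oxygen attacks the sp2 carbon C8a and the leaving bromide lies outside the new ring. C3 becomes a quaternary stereocentre under ligand control, since the C2-symmetric diamine makes the two cyclisation transition states, which differ in which CH2OH arm is bound, diastereomeric by reading ring B against the benzylic CH2. The step needs enantiotopic-group selectivity (set by the ligand and a low reaction temperature) and a single O-arylation (there is only one aryl bromide, and the remaining arm cannot reach it after closure). The quaternary carbon speeds closure through the gem-disubstituent effect, and neither 15 nor 16 has a pathway to epimerise.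

Step 12
Reactants: 16 [(3R)-5-methoxy-3-[4-methoxy-2-(methoxymethoxy)-3-(3-methylbut-2-en-1-yl)phenyl]-7-{[tri(propan-2-yl)silyl]oxy}-3,4-dihydro-2H-chromen-3-yl]methanol
Product: 17 (3S)-5-methoxy-3-[4-methoxy-2-(methoxymethoxy)-3-(3-methylbut-2-en-1-yl)phenyl]-7-{[tri(propan-2-yl)silyl]oxy}-3,4-dihydro-2H-chromene-3-carbaldehyde
Conditions: Dess–Martin periodinane, pyridine, CH2Cl2, 0 °C to rt
Reagents that add atoms: none
Why: Dess–Martin oxidation of the neopentyl primary alcohol; the aldehyde has no α-hydrogen, so C3 cannot epimerise, and pyridine buffers the acetic acid formed.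

Step 13
Reactants: 17 (3S)-5-methoxy-3-[4-methoxy-2-(methoxymethoxy)-3-(3-methylbut-2-en-1-yl)phenyl]-7-{[tri(propan-2-yl)silyl]oxy}-3,4-dihydro-2H-chromene-3-carbaldehyde
Product: 18 {[(3R)-5-methoxy-3-[4-methoxy-2-(methoxymethoxy)-3-(3-methylbut-2-en-1-yl)phenyl]-3,4-dihydro-2H-chromen-7-yl]oxy}tri(propan-2-yl)silane
Conditions: RhCl(PPh3)3 (1.1 equiv), degassed xylene, 130 °C
Reagents that add atoms: none
Why: Tsuji–Wilkinson decarbonylation: the formyl C–H adds to monovalent rhodium, CO is extruded to a tertiary alkyl hydride of trivalent rhodium, and C–H reductive elimination puts hydrogen where the formyl group stood, with retention at C3 (the descriptor changes from S to R only because the priorities change). Fast reductive elimination is relied on to outrun β-hydride loss.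

Step 14
Reactants: 18 {[(3R)-5-methoxy-3-[4-methoxy-2-(methoxymethoxy)-3-(3-methylbut-2-en-1-yl)phenyl]-3,4-dihydro-2H-chromen-7-yl]oxy}tri(propan-2-yl)silane
Product: 19 3-methoxy-6-[(3R)-5-methoxy-7-{[tri(propan-2-yl)silyl]oxy}-3,4-dihydro-2H-chromen-3-yl]-2-(3-methylbut-2-en-1-yl)phenol
Conditions: HCl (ca. 1 M) in MeOH/THF, 0 °C to rt
Reagents that add atoms: none
Why: Acid-catalysed acetal exchange with methanol removes the MOM group; the acid is kept dilute and cold because stronger acid would add the 2′-OH to the prenyl alkene, and the aryl TIPS ether should be inert here.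

Step 15
Reactants: 19 3-methoxy-6-[(3R)-5-methoxy-7-{[tri(propan-2-yl)silyl]oxy}-3,4-dihydro-2H-chromen-3-yl]-2-(3-methylbut-2-en-1-yl)phenol
Product: 20 (3R)-3-[2-hydroxy-4-methoxy-3-(3-methylbut-2-en-1-yl)phenyl]-5-methoxy-3,4-dihydro-2H-chromen-7-ol
Conditions: TBAF, AcOH (1:1), THF, 0 °C
Reagents that add atoms: none
Why: Fluoride-induced cleavage of the aryl silyl ether, buffered with acetic acid so that the electron-rich phenoxide is not left to oxidise; C3 is not acidic, so its configuration is untouched.

## Compound list

1 | 3-bromo-5-methoxyphenol | COc1cc(O)cc(Br)c1 | starting material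
2 | (3-bromo-5-methoxyphenoxy)tri(propan-2-yl)silane | COc1cc(Br)cc(O[Si](C(C)C)(C(C)C)C(C)C)c1 | intermediate
3 | 2-bromo-6-methoxy-4-{[tri(propan-2-yl)silyl]oxy}benzaldehyde | COc1cc(O[Si](C(C)C)(C(C)C)C(C)C)cc(Br)c1C=O | intermediate (not isolated)
4 | (2-bromo-6-methoxy-4-{[tri(propan-2-yl)silyl]oxy}phenyl)methanol | COc1cc(O[Si](C(C)C)(C(C)C)C(C)C)cc(Br)c1CO | intermediate
5 | [3-bromo-4-(bromomethyl)-5-methoxyphenoxy]tri(propan-2-yl)silane | COc1cc(O[Si](C(C)C)(C(C)C)C(C)C)cc(Br)c1CBr | intermediate
6 | 2-bromo-5-methoxyphenol | COc1ccc(Br)c(O)c1 | starting material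
7 | 3-chloro-3-methylbut-1-yne | CC(C)(Cl)C#C | starting material
8 | 1-bromo-4-methoxy-2-[(2-methylbut-3-yn-2-yl)oxy]benzene | COc1ccc(Br)c(OC(C)(C)C#C)c1 | intermediate
9 | 1-bromo-4-methoxy-2-[(2-methylbut-3-en-2-yl)oxy]benzene | COc1ccc(Br)c(OC(C)(C)C=C)c1 | intermediate
10 | 6-bromo-3-methoxy-2-(3-methylbut-2-en-1-yl)phenol | COc1ccc(Br)c(O)c1CC=C(C)C | intermediate
11 | 1-bromo-4-methoxy-2-(methoxymethoxy)-3-(3-methylbut-2-en-1-yl)benzene | COCOc1c(Br)ccc(OC)c1CC=C(C)C | intermediate
12 | diethyl propanedioate | CCOC(=O)CC(=O)OCC | starting material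
13 | diethyl 2-[4-methoxy-2-(methoxymethoxy)-3-(3-methylbut-2-en-1-yl)phenyl]propanedioate | CCOC(=O)C(C(=O)OCC)c1ccc(OC)c(CC=C(C)C)c1OCOC | intermediate
14 | diethyl 2-[(2-bromo-6-methoxy-4-{[tri(propan-2-yl)silyl]oxy}phenyl)methyl]-2-[4-methoxy-2-(methoxymethoxy)-3-(3-methylbut-2-en-1-yl)phenyl]propanedioate | CCOC(=O)C(Cc1c(Br)cc(O[Si](C(C)C)(C(C)C)C(C)C)cc1OC)(C(=O)OCC)c1ccc(OC)c(CC=C(C)C)c1OCOC | intermediate
15 | 2-[(2-bromo-6-methoxy-4-{[tri(propan-2-yl)silyl]oxy}phenyl)methyl]-2-[4-methoxy-2-(methoxymethoxy)-3-(3-methylbut-2-en-1-yl)phenyl]propane-1,3-diol | OCC(CO)(Cc1c(Br)cc(O[Si](C(C)C)(C(C)C)C(C)C)cc1OC)c1ccc(OC)c(CC=C(C)C)c1OCOC | intermediate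
16 | [(3R)-5-methoxy-3-[4-methoxy-2-(methoxymethoxy)-3-(3-methylbut-2-en-1-yl)phenyl]-7-{[tri(propan-2-yl)silyl]oxy}-3,4-dihydro-2H-chromen-3-yl]methanol | COc1cc(O[Si](C(C)C)(C(C)C)C(C)C)cc2c1C[C@](CO)(c1ccc(OC)c(CC=C(C)C)c1OCOC)CO2 | intermediate
17 | (3S)-5-methoxy-3-[4-methoxy-2-(methoxymethoxy)-3-(3-methylbut-2-en-1-yl)phenyl]-7-{[tri(propan-2-yl)silyl]oxy}-3,4-dihydro-2H-chromene-3-carbaldehyde | COc1cc(O[Si](C(C)C)(C(C)C)C(C)C)cc2c1C[C@](C=O)(c1ccc(OC)c(CC=C(C)C)c1OCOC)CO2 | intermediate
18 | {[(3R)-5-methoxy-3-[4-methoxy-2-(methoxymethoxy)-3-(3-methylbut-2-en-1-yl)phenyl]-3,4-dihydro-2H-chromen-7-yl]oxy}tri(propan-2-yl)silane | COc1cc(O[Si](C(C)C)(C(C)C)C(C)C)cc2c1C[C@H](c1ccc(OC)c(CC=C(C)C)c1OCOC)CO2 | intermediate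
19 | 3-methoxy-6-[(3R)-5-methoxy-7-{[tri(propan-2-yl)silyl]oxy}-3,4-dihydro-2H-chromen-3-yl]-2-(3-methylbut-2-en-1-yl)phenol | COc1cc(O[Si](C(C)C)(C(C)C)C(C)C)cc2c1C[C@H](c1ccc(OC)c(CC=C(C)C)c1O)CO2 | intermediate
20 | (3R)-3-[2-hydroxy-4-methoxy-3-(3-methylbut-2-en-1-yl)phenyl]-5-methoxy-3,4-dihydro-2H-chromen-7-ol | COc1cc(O)cc2c1C[C@H](c1ccc(OC)c(CC=C(C)C)c1O)CO2 | target

## Step count and least certain steps

Total: 15 steps. Longest linear sequence: 12 steps (from 6 through steps 4–15); the ring-A branch (steps 1–3) joins at step 9.

**Step 11 (key step).**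
- What may go wrong: poor discrimination between the two enantiotopic hydroxymethyl arms, because the ligand must tell an ortho-substituted aryl group from an arylmethyl group of similar size. Oxidative addition of the aryl bromide to monovalent copper may be slow, forcing a higher temperature that erodes selectivity. Carbonate may also slowly remove the silyl group. Changing to Pd(OAc)2 with a chiral phosphine would be a variation within the same approach.
- Fallback (from 15, back at 18): the arms are differentiated by acylation and the ring is closed last. Lipase-catalysed desymmetrising acetylation of 15 with vinyl acetate (enzyme screened for the required sense) should give the (R)-monoacetate F1. Prompt Dess–Martin oxidation, which also removes the free hydroxyl that could allow acetyl migration, gives the acetoxy aldehyde F2. RhCl(PPh3)3 then removes the formyl carbon with retention to the acetate F3, K2CO3 in MeOH frees the primary alcohol F4, and an achiral ring closure (CuI, 1,10-phenanthroline, Cs2CO3, toluene, 110 °C) should give 18.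

**Step 13.**
- What may go wrong: β-hydride loss from the tertiary alkyl rhodium hydride (towards the isoflavene) competing with reductive elimination, migration of the prenyl double bond induced by rhodium hydrides at this temperature, or sluggish reaction of the hindered neopentyl formyl group.
- Fallback (from 13, back at 18): no carbon is deleted; C3 is set by a chiral-auxiliary alkylation. Saponification of 13 (NaOH, aqueous EtOH), mild acidification and warming should give the arylacetic acid F5 by decarboxylation. Coupling with (R)-4-benzyl-1,3-oxazolidin-2-one (DCC, DMAP) gives the imide F6. Its sodium enolate (NaHMDS, −78 °C) is alkylated by 5 on the face away from the benzyl group to the imide F7. LiBH4 releases the auxiliary and gives the primary alcohol F4 (the compound of the preceding fallback), which is closed to 18 with CuI, 1,10-phenanthroline and Cs2CO3.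

**Step 9.**
- What may go wrong: slow alkylation, because a tertiary enolate meets a benzylic carbon flanked by two ortho substituents, leaving time for ionisation or self-condensation of the electron-rich benzyl bromide.
- Fallback (from 13, back at 15): the quaternary carbon is built in two smaller steps. Krapcho dealkoxycarbonylation of 13 (LiCl, wet DMSO, 140 °C) gives the ethyl arylacetate F8. Its less hindered lithium enolate (LDA, −78 °C) is alkylated by 5 to the racemic propanoate F9. A second enolisation and aldol addition to monomeric formaldehyde gives the racemic hydroxy ester F10, and LiAlH4 reduction gives 15.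

**Step 2.**
- What may go wrong: deprotonation at one of the other two ring positions, loss of LiBr to an aryne if the aryllithium warms, or bromine migration.
- Fallback (from 2, back at 4 by way of 3): electrophilic instead of anionic formylation. Rieche formylation of 2 (Cl2CHOMe, TiCl4, CH2Cl2, −78 to 0 °C) should be delivered ortho to OMe and away from the silyl ether to give 3, which NaBH4 reduces to 4. No new compound arises (F0).

## Further compounds

F1 | step 11 | (2R)-2-[(2-bromo-6-methoxy-4-{[tri(propan-2-yl)silyl]oxy}phenyl)methyl]-3-hydroxy-2-[4-methoxy-2-(methoxymethoxy)-3-(3-methylbut-2-en-1-yl)phenyl]propyl acetate | COc1cc(O[Si](C(C)C)(C(C)C)C(C)C)cc(Br)c1C[C@](CO)(c1ccc(OC)c(CC=C(C)C)c1OCOC)COC(C)=O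
F2 | step 11 | (2S)-2-[(2-bromo-6-methoxy-4-{[tri(propan-2-yl)silyl]oxy}phenyl)methyl]-2-[4-methoxy-2-(methoxymethoxy)-3-(3-methylbut-2-en-1-yl)phenyl]-3-oxopropyl acetate | COc1cc(O[Si](C(C)C)(C(C)C)C(C)C)cc(Br)c1C[C@](C=O)(c1ccc(OC)c(CC=C(C)C)c1OCOC)COC(C)=O
F3 | step 11 | (2R)-3-(2-bromo-6-methoxy-4-{[tri(propan-2-yl)silyl]oxy}phenyl)-2-[4-methoxy-2-(methoxymethoxy)-3-(3-methylbut-2-en-1-yl)phenyl]propyl acetate | COc1cc(O[Si](C(C)C)(C(C)C)C(C)C)cc(Br)c1C[C@H](c1ccc(OC)c(CC=C(C)C)c1OCOC)COC(C)=O
F4 | step 11 | (2R)-3-(2-bromo-6-methoxy-4-{[tri(propan-2-yl)silyl]oxy}phenyl)-2-[4-methoxy-2-(methoxymethoxy)-3-(3-methylbut-2-en-1-yl)phenyl]propan-1-ol | COc1cc(O[Si](C(C)C)(C(C)C)C(C)C)cc(Br)c1C[C@H](c1ccc(OC)c(CC=C(C)C)c1OCOC)CO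
F5 | step 13 | [4-methoxy-2-(methoxymethoxy)-3-(3-methylbut-2-en-1-yl)phenyl]acetic acid | OC(=O)Cc1ccc(OC)c(CC=C(C)C)c1OCOC
F6 | step 13 | (4R)-4-benzyl-3-{[4-methoxy-2-(methoxymethoxy)-3-(3-methylbut-2-en-1-yl)phenyl]acetyl}-1,3-oxazolidin-2-one | O=C(Cc1ccc(OC)c(CC=C(C)C)c1OCOC)N1[C@H](Cc2ccccc2)COC1=O
F7 | step 13 | (4R)-4-benzyl-3-[(2R)-3-(2-bromo-6-methoxy-4-{[tri(propan-2-yl)silyl]oxy}phenyl)-2-[4-methoxy-2-(methoxymethoxy)-3-(3-methylbut-2-en-1-yl)phenyl]propanoyl]-1,3-oxazolidin-2-one | COc1cc(O[Si](C(C)C)(C(C)C)C(C)C)cc(Br)c1C[C@H](c1ccc(OC)c(CC=C(C)C)c1OCOC)C(=O)N1[C@H](Cc2ccccc2)COC1=O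
F8 | step 9 | ethyl [4-methoxy-2-(methoxymethoxy)-3-(3-methylbut-2-en-1-yl)phenyl]acetate | CCOC(=O)Cc1ccc(OC)c(CC=C(C)C)c1OCOC
F9 | step 9 | ethyl 3-(2-bromo-6-methoxy-4-{[tri(propan-2-yl)silyl]oxy}phenyl)-2-[4-methoxy-2-(methoxymethoxy)-3-(3-methylbut-2-en-1-yl)phenyl]propanoate (racemic) | CCOC(=O)C(Cc1c(Br)cc(O[Si](C(C)C)(C(C)C)C(C)C)cc1OC)c1ccc(OC)c(CC=C(C)C)c1OCOC
F10 | step 9 | ethyl 2-[(2-bromo-6-methoxy-4-{[tri(propan-2-yl)silyl]oxy}phenyl)methyl]-3-hydroxy-2-[4-methoxy-2-(methoxymethoxy)-3-(3-methylbut-2-en-1-yl)phenyl]propanoate (racemic) | CCOC(=O)C(CO)(Cc1c(Br)cc(O[Si](C(C)C)(C(C)C)C(C)C)cc1OC)c1ccc(OC)c(CC=C(C)C)c1OCOC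
F0 | step 2 | none | none
A1 | alternative 1 | methyl 2-[2-({2,4-bis[(tert-butyldimethylsilyl)oxy]-6-methoxyphenyl}methoxy)-4-methoxy-3-(3-methylbut-2-en-1-yl)phenyl]-2-diazoacetate | COC(=O)C(=[N+]=[N-])c1ccc(OC)c(CC=C(C)C)c1OCc1c(OC)cc(O[Si](C)(C)C(C)(C)C)cc1O[Si](C)(C)C(C)(C)C
A2 | alternative 1 | methyl (2R,3S)-2-{2,4-bis[(tert-butyldimethylsilyl)oxy]-6-methoxyphenyl}-6-methoxy-7-(3-methylbut-2-en-1-yl)-2,3-dihydro-1-benzofuran-3-carboxylate (2,3-cis) | COC(=O)[C@@H]1[C@H](c2c(OC)cc(O[Si](C)(C)C(C)(C)C)cc2O[Si](C)(C)C(C)(C)C)Oc2c(CC=C(C)C)c(OC)ccc21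
A3 | alternative 1 | (6aR,11aR)-1,9-dimethoxy-10-(3-methylbut-2-en-1-yl)-6a,11a-dihydro-6H-[1]benzofuro[3,2-c]chromen-3-ol | COc1cc(O)cc2c1[C@@H]1Oc3c(CC=C(C)C)c(OC)ccc3[C@@H]1CO2
A4 | alternative 2 | 3-(prop-2-en-1-yloxy)cyclobut-2-en-1-one | C=CCOC1=CC(=O)C1
A5 | alternative 2 | tert-butyl({(2R)-5-methoxy-2-[4-methoxy-2-(methoxymethoxy)-3-(3-methylbut-2-en-1-yl)phenyl]pent-4-yn-1-yl}oxy)dimethylsilane | COC#CC[C@H](c1ccc(OC)c(CC=C(C)C)c1OCOC)CO[Si](C)(C)C(C)(C)C
A6 | alternative 2 | 2-{(2R)-3-[(tert-butyldimethylsilyl)oxy]-2-[4-methoxy-2-(methoxymethoxy)-3-(3-methylbut-2-en-1-yl)phenyl]propyl}-3-methoxy-5-(prop-2-en-1-yloxy)phenol | COc1cc(OCC=C)cc(O)c1C[C@H](c1ccc(OC)c(CC=C(C)C)c1OCOC)CO[Si](C)(C)C(C)(C)C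
A7 | alternative 3 | (3E)-1-diazo-4-[(3R)-5-methoxy-7-{[tri(propan-2-yl)silyl]oxy}-3,4-dihydro-2H-chromen-3-yl]but-3-en-2-one | COc1cc(O[Si](C(C)C)(C(C)C)C(C)C)cc2c1C[C@H](/C=C/C(=O)C=[N+]=[N-])CO2
A8 | alternative 3 | 1-methoxy-5-methylhex-4-en-1-yne | COC#CCC=C(C)C
A9 | alternative 3 | 3-methoxy-6-[(3R)-5-methoxy-7-{[tri(propan-2-yl)silyl]oxy}-3,4-dihydro-2H-chromen-3-yl]-2-(3-methylbut-2-en-1-yl)phenol (identical with 19) | COc1cc(O[Si](C(C)C)(C(C)C)C(C)C)cc2c1C[C@H](c1ccc(OC)c(CC=C(C)C)c1O)CO2
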